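Ring A of gravicycle is a 5-alkylresorcinol: its two oxygen-bearing carbons both lie meta to the ring carbon attached to chain carbon C14, the oxygenation pattern of a folded tetraketide. Everything therefore rests on opening ring A between that chain-bearing carbon and its neighbour, which carries a temporary ester. In one operation a diketo-dioxinone is unmasked to a triketo ester and cyclised by aldol condensation into the aromatic ring. The precursor is an open chain with the dioxinone at one end and the 4-fluoro-3,5-dimethoxyphenyl ketone (ring B, future C1) at the other; the ketone later activates fluoride displacement for the ether macrocyclisation and is finally reduced enantioselectively.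

Key step: step 6

Assumption: aryl bromide 3 (and 2-bromo-5-iodo-1,3-dimethoxybenzene, needed only in a fallback) is taken as purchasable; chain carbons are numbered C1 (carbinol carbon on ring B) to C14 (carbon on ring A), and the stereocentre C1 is (R).

Step 1
Reactants: 1 pentadecanolide
Product: 2 15-hydroxy-N-methoxy-N-methylpentadecanamide
Conditions: MeNHOMe·HCl (2 equiv), iPrMgCl (4 equiv), THF, −20 to 0 °C; aq. HCl (1 M)
Reagents that add atoms: N,O-dimethylhydroxylamine hydrochloride, CNOC.Cl
Why: The chloromagnesium amide of N,O-dimethylhydroxylamine opens the unstrained macrolactone by acyl substitution (Weinreb aminolysis of an ester), and the distant alkoxide has no tendency to close the large ring again.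

Step 2
Reactants: 2 15-hydroxy-N-methoxy-N-methylpentadecanamide; 3 5-bromo-2-fluoro-1,3-dimethoxybenzene
Product: 5 1-(4-fluoro-3,5-dimethoxyphenyl)-15-hydroxypentadecan-1-one, via aryllithium 4 (not isolated)
Conditions: 3 (1.4 equiv), n-BuLi (1.35 equiv), THF, −78 °C; 2 premixed with iPrMgCl (1.0 equiv, THF, −40 °C); −78 to 0 °C; aq. HCl (1 M)
Reagents that add atoms: none
Why: Bromine–lithium exchange gives an aryllithium whose fluorine is para and so cannot eliminate to an aryne, and its addition to the amide stops at the chelated tetrahedral adduct (Weinreb ketone synthesis) while the hydroxyl is masked in the flask as its magnesium alkoxide.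

Step 3
Reactants: 5 1-(4-fluoro-3,5-dimethoxyphenyl)-15-hydroxypentadecan-1-one
Product: 6 15-(4-fluoro-3,5-dimethoxyphenyl)-15-oxopentadecanoic acid
Conditions: TEMPO (0.2 equiv), PhI(OAc)2 (2.5 equiv), MeCN/H2O 1:1, rt
Reagents that add atoms: water, O
Why: The oxoammonium salt from TEMPO oxidises the primary alcohol to the aldehyde and, through its hydrate, to the acid (TEMPO/PhI(OAc)2 oxidation), conditions that leave the aryl ketone, the aryl fluoride and the methyl ethers untouched.

Step 4
Reactants: 7 2,2,6-trimethyl-4H-1,3-dioxin-4-one; 8 acetyl chloride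
Product: 10 2,2-dimethyl-6-(2-oxopropyl)-4H-1,3-dioxin-4-one, via lithium dienolate 9 (not isolated)
Conditions: 7 (2 equiv), LiN(SiMe3)2 (2 equiv), THF, −78 °C; 8 (1 equiv), −78 °C; aq. HCl (1 M)
Reagents that add atoms: none
Why: LiN(SiMe3)2 removes a proton from the 6-methyl group and the vinylogous enolate is acylated at that terminal carbon by the acid chloride (vinylogous Claisen acylation), the second equivalent of enolate taking up the acidic proton of the product.

Step 5
Reactants: 6 15-(4-fluoro-3,5-dimethoxyphenyl)-15-oxopentadecanoic acid; 10 2,2-dimethyl-6-(2-oxopropyl)-4H-1,3-dioxin-4-one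
Product: 13 6-[18-(4-fluoro-3,5-dimethoxyphenyl)-2,4,18-trioxooctadecyl]-2,2-dimethyl-4H-1,3-dioxin-4-one, via acyl imidazole 11 (not isolated), via dilithium dienolate 12 (not isolated)
Conditions: 6, CDI (1.1 equiv), THF, rt; 10 (3.2 equiv), LiN(iPr)2 (6.4 equiv), THF, −78 °C; mix at −78 °C, 1 h; aq. HCl (1 M)
Reagents that add atoms: none
Why: The terminal carbon of the dianion of 10 is acylated by the imidazolide (Claisen-type acylation of a 1,3-dicarbonyl dianion), which is far more electrophilic than the aryl ketone and whose product is deprotonated at once, so that any reversible aldol addition at the ketone drains back to the acylation.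

Step 6
Reactants: 13 6-[18-(4-fluoro-3,5-dimethoxyphenyl)-2,4,18-trioxooctadecyl]-2,2-dimethyl-4H-1,3-dioxin-4-one; 14 methanol
Product: 17 methyl 2-[14-(4-fluoro-3,5-dimethoxyphenyl)-14-oxotetradecyl]-4,6-dihydroxybenzoate, via acylketene 15 (not isolated), via triketo ester 16 (not isolated)
Conditions: MeOH (10 equiv), PhMe, 110 °C, sealed tube; then Cs2CO3 (2 equiv), MeOH, rt; then HCl/MeOH (1.25 M), rt
Reagents that add atoms: methanol (14), CO
Why: Heating breaks the dioxinone by a retro-[4+2] cycloreversion into acetone and acylketene 15, which adds methanol to give triketo ester 16; the closest known reaction type is dioxinone thermolysis with ketene trapping followed by polyketide-type aldol aromatisation of a 3,5,7-triketo ester to a 6-alkyl resorcylate. With the ester carbon of 16 counted as position 1, Cs2CO3 enolises the position 2 methylene and this carbon attacks the position 7 ketone, so ring A closes as a six-membered carbocycle by intramolecular aldol addition (6-enolexo-exo-trig) through the bond between the chain-bearing carbon and its ester-bearing neighbour. HCl in methanol then dehydrates the aldol and the dienone enolises to the aromatic resorcylate; no stereocentre is formed. The step needs aldol closure (position 2 onto position 7) to win over Claisen closure (position 6 onto the ester carbonyl), and the non-chelating carbonate base in methanol secures this because the ketone is the better electrophile, whereas a magnesium alkoxide would template the Claisen mode. The position 8 methylene, activated by one carbonyl only, is not enolised by carbonate, so the other possible six-ring aldol (onto position 3) stays silent. The ring B ketone lies thirteen methylenes away and its fluoride is untouched at room temperature, so both pass through unchanged.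

Step 7
Reactants: 17 methyl 2-[14-(4-fluoro-3,5-dimethoxyphenyl)-14-oxotetradecyl]-4,6-dihydroxybenzoate
Product: 19 14-(3,5-dihydroxyphenyl)-1-(4-fluoro-3,5-dimethoxyphenyl)tetradecan-1-one, via resorcylic acid 18 (not isolated)
Conditions: NaOH (2 M aq.)/1,4-dioxane 1:1, 95 °C, Ar; then HCl to pH 1, 90 °C
Reagents that add atoms: none
Why: Hot aqueous hydroxide saponifies the hindered salicylate-type ester and, after acidification, the 2,4-dihydroxybenzoic acid loses CO2 by ipso-protonation (saponification and protodecarboxylation of a beta-resorcylic acid), while solvated hydroxide is too poor a nucleophile to displace the hindered fluoride.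

Step 8
Reactants: 19 14-(3,5-dihydroxyphenyl)-1-(4-fluoro-3,5-dimethoxyphenyl)tetradecan-1-one
Product: 20 macrocyclic diaryl ether ketone bearing two methoxy groups on ring B (22-membered ring)
Conditions: Cs2CO3 (3 equiv), DMSO (0.003 M, slow addition of 19), 140 °C, Ar
Reagents that add atoms: none
Why: A ring A phenoxide adds to the fluorine-bearing carbon of ring B, the charge of the Meisenheimer adduct is taken up by the para ketone and fluoride leaves (intramolecular SNAr macrocyclisation by addition–elimination); the two phenol oxygens of 19 are equivalent, so only one 22-membered diaryl ether can form, the free resorcinol is a better nucleophile than its ester-bearing precursor, and high dilution holds back oligomers.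

Step 9
Reactants: 20 macrocyclic diaryl ether ketone bearing two methoxy groups on ring B
Product: 21 macrocyclic triphenol ketone
Conditions: BBr3 (6 equiv), CH2Cl2, −78 °C to rt; H2O
Reagents that add atoms: none
Why: BBr3 binds each methoxy oxygen and bromide removes the methyl group by SN2 (Lewis acid cleavage of aryl methyl ethers), whereas the diaryl ether offers no sp3 carbon to attack and the ketone is released again on hydrolysis.

Step 10
Reactants: 21 macrocyclic triphenol ketone
Product: 22 gravicycle, the (R)-carbinol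
Conditions: RuCl(p-cymene)[(R,R)-TsDPEN] (5 mol %), HCO2H/Et3N 5:2, DMF, 40 °C
Reagents that add atoms: none
Why: The RuH/NH catalyst passes hydride and proton to the ketone in an outer-sphere six-membered transition state (Noyori–Ikariya asymmetric transfer hydrogenation), the aryl ring lying under the p-cymene ligand so that the (R,R)-diamine delivers hydride to the Si face of C1 and sets the (R) carbinol in the same sense as for acetophenone, and loss of CO2 makes the reduction irreversible so the only stereocentre is set last and is not exposed to later steps.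

Compound list
1 | pentadecanolide (oxacyclohexadecan-2-one) | O=C1CCCCCCCCCCCCCCO1 | starting material
2 | 15-hydroxy-N-methoxy-N-methylpentadecanamide | CON(C)C(=O)CCCCCCCCCCCCCCO | intermediate
3 | 5-bromo-2-fluoro-1,3-dimethoxybenzene | COc1cc(Br)cc(OC)c1F | starting material
4 | (4-fluoro-3,5-dimethoxyphenyl)lithium (not isolated) | [Li]c1cc(OC)c(F)c(OC)c1 | intermediate
5 | 1-(4-fluoro-3,5-dimethoxyphenyl)-15-hydroxypentadecan-1-one | OCCCCCCCCCCCCCCC(=O)c1cc(OC)c(F)c(OC)c1 | intermediate
6 | 15-(4-fluoro-3,5-dimethoxyphenyl)-15-oxopentadecanoic acid | OC(=O)CCCCCCCCCCCCCC(=O)c1cc(OC)c(F)c(OC)c1 | intermediate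
7 | 2,2,6-trimethyl-4H-1,3-dioxin-4-one | CC1=CC(=O)OC(C)(C)O1 | starting material
8 | acetyl chloride | CC(Cl)=O | starting material
9 | lithium dienolate of 7, lithium 2,2-dimethyl-6-methylidene-1,3-dioxin-4-olate (not isolated) | C=C1C=C(O[Li])OC(C)(C)O1 | intermediate
10 | 2,2-dimethyl-6-(2-oxopropyl)-4H-1,3-dioxin-4-one | CC(=O)CC1=CC(=O)OC(C)(C)O1 | intermediate
11 | acyl imidazole of 6, 1-(4-fluoro-3,5-dimethoxyphenyl)-15-(imidazol-1-yl)pentadecane-1,15-dione (not isolated) | O=C(CCCCCCCCCCCCCC(=O)c1cc(OC)c(F)c(OC)c1)n1ccnc1 | intermediate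
12 | dilithium dienolate (dianion) of 10 (not isolated) | C=C(O[Li])C=C1C=C(O[Li])OC(C)(C)O1 | intermediate
13 | 6-[18-(4-fluoro-3,5-dimethoxyphenyl)-2,4,18-trioxooctadecyl]-2,2-dimethyl-4H-1,3-dioxin-4-one (diketo-dioxinone, key-step precursor) | CC1(C)OC(=O)C=C(CC(=O)CC(=O)CCCCCCCCCCCCCC(=O)c2cc(OC)c(F)c(OC)c2)O1 | intermediate
14 | methanol | CO | starting material
15 | acylketene from 13, 20-(4-fluoro-3,5-dimethoxyphenyl)icos-1-ene-1,3,5,7,20-pentaone (not isolated) | O=C=CC(=O)CC(=O)CC(=O)CCCCCCCCCCCCCC(=O)c1cc(OC)c(F)c(OC)c1 | intermediate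
16 | methyl 21-(4-fluoro-3,5-dimethoxyphenyl)-3,5,7,21-tetraoxohenicosanoate (triketo ester, not isolated) | COC(=O)CC(=O)CC(=O)CC(=O)CCCCCCCCCCCCCC(=O)c1cc(OC)c(F)c(OC)c1 | intermediate
17 | methyl 2-[14-(4-fluoro-3,5-dimethoxyphenyl)-14-oxotetradecyl]-4,6-dihydroxybenzoate (ring A resorcylate, key-step product) | COC(=O)c1c(O)cc(O)cc1CCCCCCCCCCCCCC(=O)c1cc(OC)c(F)c(OC)c1 | intermediate
18 | 2-[14-(4-fluoro-3,5-dimethoxyphenyl)-14-oxotetradecyl]-4,6-dihydroxybenzoic acid (not isolated) | OC(=O)c1c(O)cc(O)cc1CCCCCCCCCCCCCC(=O)c1cc(OC)c(F)c(OC)c1 | intermediate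
19 | 14-(3,5-dihydroxyphenyl)-1-(4-fluoro-3,5-dimethoxyphenyl)tetradecan-1-one | Oc1cc(O)cc(CCCCCCCCCCCCCC(=O)c2cc(OC)c(F)c(OC)c2)c1 | intermediate
20 | 22-membered macrocycle: ring A is a 5-hydroxy-1,3-phenylene bonded at C1 to chain carbon C14 and at C3 to the ether oxygen; that oxygen is bonded to C4 of ring B, a 3,5-dimethoxy-1,4-phenylene whose C1 carries the ketone C1 of the thirteen-methylene chain | Oc1cc2cc(c1)Oc1c(OC)cc(cc1OC)C(=O)CCCCCCCCCCCCC2 | intermediate
21 | the same macrocyclic ketone with ring B as a 3,5-dihydroxy-1,4-phenylene (triphenol ketone) | Oc1cc2cc(c1)Oc1c(O)cc(cc1O)C(=O)CCCCCCCCCCCCC2 | intermediate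
22 | gravicycle: macrocycle 21 with C1 reduced to the (R)-configured secondary alcohol | Oc1cc2cc(c1)Oc1c(O)cc(cc1O)[C@H](O)CCCCCCCCCCCCC2 | target

Total step count: 10
Longest linear sequence: 9 steps (steps 1, 2, 3, 5, 6, 7, 8, 9 and 10, from pentadecanolide)

Steps most likely to fail

Step 8. The fluoride is flanked by two methoxy groups and activated by one para ketone only, so displacement may be slower than intermolecular etherification and base-induced condensation at the ketone, and oligomers would then take over. The fallback replaces addition–elimination by a copper-mediated Ullmann ether closure of the bromo series; it sets out from amide 2 and comes back at macrocycle 20.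
- Iodine–magnesium exchange of 2-bromo-5-iodo-1,3-dimethoxybenzene with iPrMgCl·LiCl (THF, −20 °C) should give (4-bromo-3,5-dimethoxyphenyl)magnesium chloride F1.
- F1 adds to the magnesium alkoxide of 2 to give 1-(4-bromo-3,5-dimethoxyphenyl)-15-hydroxypentadecan-1-one F2.
- The conditions of steps 3, 5, 6 and 7 then lead through 15-(4-bromo-3,5-dimethoxyphenyl)-15-oxopentadecanoic acid F3, its acyl imidazole F4, the bromo diketo-dioxinone F5, the bromo acylketene F6, the bromo triketo ester F7, the bromo methyl resorcylate F8 and the bromo resorcylic acid F9 to 1-(4-bromo-3,5-dimethoxyphenyl)-14-(3,5-dihydroxyphenyl)tetradecan-1-one F10.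
- F10 is cyclised with CuI, picolinic acid and K3PO4 in DMSO at 100 °C under high dilution to give 20.

Step 5. The dianion is a strong base and nucleophile, so enolisation of the aryl ketone, addition to it, or proton transfer from imidazole may consume it before the acylation is complete. The fallback uses soft enolisation in place of a dianion; it sets out from acid 6 and comes back at 13.
- Acid 6 with (COCl)2 and catalytic DMF in CH2Cl2 gives 15-(4-fluoro-3,5-dimethoxyphenyl)-15-oxopentadecanoyl chloride F11.
- Separately, dienolate 9 is acylated with allyl malonyl chloride to give allyl 4-(2,2-dimethyl-4-oxo-4H-1,3-dioxin-6-yl)-3-oxobutanoate F12.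
- MgCl2 and pyridine in CH2Cl2 at 0 °C join F11 and F12 at the doubly activated carbon to give the C-acylated allyl keto ester F13.
- Pd(PPh3)4 with morpholine in THF removes the allyl group and CO2 from F13 to give 13.

Step 6. The acylketene may be captured by an enol oxygen of its own chain (pyranone formation) before methanol reaches it, or the triketo ester may close in the Claisen sense, so the resorcylate would form inefficiently. The fallback aromatises first and opens the dioxinone afterwards; it sets out from 13 and comes back at 17.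
- Et3N in CH2Cl2 at rt should make the same ring bond with the dioxinone intact and give 5-[14-(4-fluoro-3,5-dimethoxyphenyl)-14-oxotetradecyl]-7-hydroxy-2,2-dimethyl-4H-1,3-benzodioxin-4-one F14.
- K2CO3 in MeOH at 50 °C then opens the acetonide lactone of F14 by transesterification to give 17.

Further compounds
F1 | step 8 | (4-bromo-3,5-dimethoxyphenyl)magnesium chloride | Cl[Mg]c1cc(OC)c(Br)c(OC)c1
F2 | step 8 | 1-(4-bromo-3,5-dimethoxyphenyl)-15-hydroxypentadecan-1-one | OCCCCCCCCCCCCCCC(=O)c1cc(OC)c(Br)c(OC)c1
F3 | step 8 | 15-(4-bromo-3,5-dimethoxyphenyl)-15-oxopentadecanoic acid | OC(=O)CCCCCCCCCCCCCC(=O)c1cc(OC)c(Br)c(OC)c1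
F4 | step 8 | acyl imidazole of F3 | O=C(CCCCCCCCCCCCCC(=O)c1cc(OC)c(Br)c(OC)c1)n1ccnc1
F5 | step 8 | 6-[18-(4-bromo-3,5-dimethoxyphenyl)-2,4,18-trioxooctadecyl]-2,2-dimethyl-4H-1,3-dioxin-4-one | CC1(C)OC(=O)C=C(CC(=O)CC(=O)CCCCCCCCCCCCCC(=O)c2cc(OC)c(Br)c(OC)c2)O1
F6 | step 8 | bromo acylketene from F5 | O=C=CC(=O)CC(=O)CC(=O)CCCCCCCCCCCCCC(=O)c1cc(OC)c(Br)c(OC)c1
F7 | step 8 | methyl 21-(4-bromo-3,5-dimethoxyphenyl)-3,5,7,21-tetraoxohenicosanoate | COC(=O)CC(=O)CC(=O)CC(=O)CCCCCCCCCCCCCC(=O)c1cc(OC)c(Br)c(OC)c1
F8 | step 8 | methyl 2-[14-(4-bromo-3,5-dimethoxyphenyl)-14-oxotetradecyl]-4,6-dihydroxybenzoate | COC(=O)c1c(O)cc(O)cc1CCCCCCCCCCCCCC(=O)c1cc(OC)c(Br)c(OC)c1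
F9 | step 8 | 2-[14-(4-bromo-3,5-dimethoxyphenyl)-14-oxotetradecyl]-4,6-dihydroxybenzoic acid | OC(=O)c1c(O)cc(O)cc1CCCCCCCCCCCCCC(=O)c1cc(OC)c(Br)c(OC)c1
F10 | step 8 | 1-(4-bromo-3,5-dimethoxyphenyl)-14-(3,5-dihydroxyphenyl)tetradecan-1-one | Oc1cc(O)cc(CCCCCCCCCCCCCC(=O)c2cc(OC)c(Br)c(OC)c2)c1
F11 | step 5 | 15-(4-fluoro-3,5-dimethoxyphenyl)-15-oxopentadecanoyl chloride | O=C(Cl)CCCCCCCCCCCCCC(=O)c1cc(OC)c(F)c(OC)c1
F12 | step 5 | allyl 4-(2,2-dimethyl-4-oxo-4H-1,3-dioxin-6-yl)-3-oxobutanoate | C=CCOC(=O)CC(=O)CC1=CC(=O)OC(C)(C)O1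
F13 | step 5 | allyl 2-[15-(4-fluoro-3,5-dimethoxyphenyl)-15-oxopentadecanoyl]-4-(2,2-dimethyl-4-oxo-4H-1,3-dioxin-6-yl)-3-oxobutanoate | C=CCOC(=O)C(C(=O)CC1=CC(=O)OC(C)(C)O1)C(=O)CCCCCCCCCCCCCC(=O)c1cc(OC)c(F)c(OC)c1
F14 | step 6 | 5-[14-(4-fluoro-3,5-dimethoxyphenyl)-14-oxotetradecyl]-7-hydroxy-2,2-dimethyl-4H-1,3-benzodioxin-4-one | CC1(C)OC(=O)c2c(CCCCCCCCCCCCCC(=O)c3cc(OC)c(F)c(OC)c3)cc(O)cc2O1
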